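Compound numbers 1–19 are those of the steps and of the compound list below. Unprimed atoms and rings A, B, C belong to the upper flavan; primed atoms and rings D, E, F belong to the lower 6-methylflavan.

## Analysis of the target

Compound 19 is a biflavanoid, fisetinidol-(4α→8)-6-methylcatechin. An upper 5-deoxyflavan-3-ol (ring A with one phenol at C7, catechol ring B, pyran ring C) is bonded through C4 to C8' of a lower catechin unit that carries a methyl group at C6' (ring D, catechol ring E, pyran ring F). There are five stereocentres. C2 (R), C3 (S) and C4 (S) on ring C are all-trans, with the C2 and C4 aryl groups on one face and the C3 hydroxyl on the other. C2' (R) and C3' (S) on ring F are trans, as in (+)-catechin. The two sets are remote from each other, so their relationship must be fixed by absolute control at C4 or by separating diastereomers. Ring D is hexasubstituted, and the C4–C8' bond joins a benzylic methine to an arene carbon flanked by two oxygen-bearing carbons, so this junction is crowded. The sensitive groups are the seven phenols (two catechols, easily oxidised), the benzylic C2–O1 and C2'–O1' bonds of the pyran rings, and the C4–C8' bond, which acid can cleave at the electron-rich ring D. The hard points are making C4 with the correct configuration relative to ring F, placing methyl at C6' and the upper unit at C8', and obtaining the 2,3-trans-3,4-trans pattern. The strategy rests on ring C: O1 and C4 sit on adjacent carbons of ring A (C8a and C4a), so O1–C8a–C4a–C4 is a masked ortho-quinone methide. C2–C3, with ring B on C2 and the hydroxyl on C3 trans to both aryl groups, is an arylacetylene after hydroboration is taken back.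

## Retrosynthetic reasoning

**19 to 18.** The eight O–benzyl bonds are cut last. Benzyl ethers are the only protecting group on the main line because they survive organolithium chemistry, Brønsted acid catalysis and hydroboration, and all fall in one neutral hydrogenolysis. The forward step has to spare the benzylic C–O bonds of rings C and F.

**18 to 16.** The C3–O and C2–H bonds are removed to give the C2=C3 enol ether of 16. Ring C of 18 has the hydroxyl trans to both neighbours, which is what a syn hydroboration from the face opposite the C4 substituent delivers. C2 and C3 are therefore not made independently but relayed from C4. The forward step must place boron at C3 and approach anti to ring D.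

**16 to 12 and 14.** Here O1–C2 and C3–C4 are cut. This removes ring C altogether and leaves a diaryl carbinol 12, which ionises to a ring A ortho-quinone methide 15, and the arylacetylene 14. Cutting C4–C8' instead would require a complete, enantiopure upper flavan with a leaving group at C4, made separately with three stereocentres. The chosen cut makes one partner achiral and the other a catechin derivative, and creates only one stereocentre, C4, in the union. The forward reaction has to form both bonds with the aryl group on C2 and choose one face of the planar methide carbon.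

**12 to 11, then to 7 and 9.** The O-allyl bond of 11 is cut first, then the bond between the carbinol carbon and C8'. The carbinol configuration is irrelevant because it is lost on ionisation, so a plain addition of aryllithium 10 (from bromide 7) to aldehyde 9 suffices. The ortho-phenol of ring A is masked as an allyl ether during the addition because a free phenol would quench the aryllithium. Allyl is chosen because it leaves under neutral conditions that do not ionise the very labile carbinol.

**7 back to 1.** The C6–methyl of 7 is traced to the formyl group of 6, and the C8–Br and C6–CHO bonds are cut in turn to reach 3, then 2 and 1. Ring D with its ether oxygen, ring F and both of its stereocentres are bought as (+)-catechin 1. Electrophilic bromination of 3 prefers C8, so bromine first blocks C8 while the one remaining position, C6, is formylated, and then serves as the handle for lithiation. The forward sequence must keep C2 and C3 of the catechin unit untouched, which the full benzylation ensures.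

**9 from 8, and 14 from 13.** The allyl ether of 9 is cut back to the phenol 8. The alkyne carbon of 14 is removed to give aldehyde 13, a one-carbon homologation in the forward direction.

## Alternatives that were turned down

**Alternative 1: benzannulation that builds ring D.** The disconnection cuts C8'–C8a' and C6'–C7' of ring D. In the forward step the cyclobutenone A3 is heated with the 4-flavanyl siloxyalkyne A2. Ring opening gives a vinylketene, which adds the ynol ether, reopens and electrocyclises to the phenol A1. In its favour, the mechanism fixes the position of all six substituents of ring D and delivers the three oxygens differentiated. On this point it is stronger than the chosen route, which relies on the innate C8 preference of bromination and on a blocking tactic. Against it, A2 already contains the whole upper unit with C2, C3 and C4 set and a fragile ynol ether at a propargylic, doubly activated C4. A3 is a tetrasubstituted cyclobutenone needing its own multistep synthesis. After A1, ring F with C2' and C3' must still be built from the cinnamyl chain by asymmetric oxidation and cyclisation. The alternative therefore discards the ring and two stereocentres that (+)-catechin 1 supplies and leaves the origin of C4 unsolved. The chosen route offers, in place of guaranteed arene regiochemistry, a much shorter path in which rings D and F are purchased.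

**Alternative 2: epoxide–arene cyclisation that closes ring F.** The disconnection cuts C4'–C4a'. In the forward step the aryl ether epoxide A5, in a strongly ionising fluorinated alcohol, is attacked at its primary carbon by the only free carbon of ring D, giving the octa-O-benzyl ether A4 with a free C3' hydroxyl. In its favour, there is no regiochemical choice on the arene, no new stereocentre is formed, and the conditions are mild and metal-free. Its key step is thus more predictable than the chosen one, whose face selectivity is open. Against it, A5 requires etherification of a phenol flanked by the bulky flavanyl group with a secondary benzylic carbon of defined configuration. That substitution is hard, and the ionising medium can also break this benzylic ether. Attack at the secondary epoxide carbon would give a five-membered ring. The upper unit with its C4 stereocentre must also exist before this step, so the central problem is only moved earlier. The chosen strategy offers convergence on a catechin-derived nucleophile and a direct answer to how C4 is made.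

**Alternative 3: double arylation of an aldehyde.** The disconnection cuts C4–C8' and C4–C4a. In the forward step a strong Lewis acid activates the aldehyde A7, the free C8' position of the protected 6-methylcatechin A8 attacks it, the resulting carbinol ionises, and ring A closes onto the cation to give the nona-O-benzyl ether A6. In its favour, it is highly convergent, the nucleophile A8 has a single free position, and the C4 configuration is set by substrate control, trans to the C3 benzyloxy group, without a chiral catalyst. On the predictability of C4 it is stronger than the chosen route. Against it, A7 is an α-benzyloxy aldehyde with a β-aryloxy benzylic centre, so two stereocentres must be made by asymmetric synthesis over several steps. It can epimerise at C3 and lose the aryloxide by β-elimination under the Lewis acid. Ring A, with one ether oxygen only, is a weak nucleophile, so the long-lived cation next to ring D may be captured by a second molecule of A8, or closure may occur between the two oxygens of ring A. The chosen strategy builds the same C4 from an achiral aldehyde and an achiral alkyne and derives C2 and C3 from C4, so no separate asymmetric synthesis of the upper unit is needed. Its price is an uncertain, catalyst-controlled face selection, whose failure would give separable diastereomers.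

Key step: step 10

## Assumptions

- Compounds 8 and 13 are taken as purchased materials.
- The sense of induction of the chiral phosphoric acid on this substrate cannot be predicted with confidence. The (R) acid is written, and its antipode would be used if the (R) acid favours the wrong face.
- Compounds 11 and 12 are formed as mixtures of carbinol epimers, which is of no consequence because that centre is planarised in step 10.

## Route

Step 1
Reactants: 1 (+)-catechin
Product: 2 5,7,3',4'-tetra-O-benzyl-(+)-catechin, (2R,3S)-5,7-bis(benzyloxy)-2-[3,4-bis(benzyloxy)phenyl]chroman-3-ol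
Conditions: BnBr (4.4 equiv), K2CO3, DMF, 0 °C to rt, Ar
Reagents that add atoms: benzyl bromide, BrCc1ccccc1
Why: Williamson etherification; carbonate deprotonates the four phenols but not the secondary alcohol, and the low temperature and exclusion of air limit C-benzylation and base-induced epimerisation at C2.

Step 2
Reactants: 2 5,7,3',4'-tetra-O-benzyl-(+)-catechin
Product: 3 3,5,7,3',4'-penta-O-benzyl-(+)-catechin, (2R,3S)-3,5,7-tris(benzyloxy)-2-[3,4-bis(benzyloxy)phenyl]chromane
Conditions: NaH, BnBr, n-Bu4NI (cat.), DMF, 0 °C to rt
Reagents that add atoms: benzyl bromide, BrCc1ccccc1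
Why: Williamson etherification of the secondary alkoxide; with no free phenol left, the ring-opening pathway that epimerises C2 is closed, so both stereocentres are retained.

Step 3
Reactants: 3 3,5,7,3',4'-penta-O-benzyl-(+)-catechin
Product: 4 (2R,3S)-8-bromo-3,5,7-tris(benzyloxy)-2-[3,4-bis(benzyloxy)phenyl]chromane
Conditions: N-bromosuccinimide (1.0 equiv), CH2Cl2, −78 to 0 °C
Reagents that add atoms: N-bromosuccinimide, O=C1CCC(=O)N1Br
Why: Electrophilic aromatic bromination; in 5,7-dialkoxyflavans the C8 position reacts first, so one equivalent of reagent at low temperature should give the 8-bromide and leave C6 free.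

Step 4
Reactants: 4 the 8-bromide
Product: 6 (2R,3S)-8-bromo-3,5,7-tris(benzyloxy)-2-[3,4-bis(benzyloxy)phenyl]chromane-6-carbaldehyde, via iminium chloride 5 (not isolated)
Conditions: POCl3, DMF, ClCH2CH2Cl, 0 to 70 °C; then aq NaOAc
Reagents that add atoms: N,N-dimethylformamide, CN(C)C=O; water, O
Why: Vilsmeier–Haack formylation; C6 is the only free position of ring D and is activated by two ortho and one para oxygen, while the catechol ether ring is far less reactive, and hydrolysis of iminium salt 5 on work-up releases the aldehyde.

Step 5
Reactants: 6 the 6-carbaldehyde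
Product: 7 (2R,3S)-8-bromo-6-methyl-3,5,7-tris(benzyloxy)-2-[3,4-bis(benzyloxy)phenyl]chromane
Conditions: Et3SiH (4 equiv), CF3CO2H, CH2Cl2, 0 °C
Reagents that add atoms: none
Why: Ionic hydrogenation; the protonated aldehyde takes one hydride, the resulting benzylic alcohol ionises to a cation stabilised by three ring oxygens and takes a second hydride, and the aryl bromide and benzyl ethers should not react with silane and acid at 0 °C.

Step 6
Reactants: 8 4-(benzyloxy)-2-hydroxybenzaldehyde
Product: 9 2-(allyloxy)-4-(benzyloxy)benzaldehyde
Conditions: allyl bromide, K2CO3, DMF, rt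
Reagents that add atoms: allyl bromide, C=CCBr
Why: Williamson etherification of the hydrogen-bonded ortho-phenol; the allyl group is small, stable to organolithium reagents at low temperature and removable later without acid.

Step 7
Reactants: 7 the 8-bromo-6-methyl compound; 9 2-(allyloxy)-4-(benzyloxy)benzaldehyde
Product: 11 [2-(allyloxy)-4-(benzyloxy)phenyl][(2R,3S)-6-methyl-3,5,7-tris(benzyloxy)-2-[3,4-bis(benzyloxy)phenyl]chroman-8-yl]methanol (both carbinol epimers), via aryllithium 10 (not isolated)
Conditions: n-BuLi (1.05 equiv), THF, −78 °C; then 9, −78 to −40 °C; aq NH4Cl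
Reagents that add atoms: none
Why: Bromine–lithium exchange followed by 1,2-addition to a non-enolisable aldehyde; exchange is faster than benzylic deprotonation at −78 °C and the aryllithium is held by its two flanking ether oxygens, and the new carbinol centre forms without control, which does not matter.

Step 8
Reactants: 11 the allyl-protected diaryl carbinol
Product: 12 [4-(benzyloxy)-2-hydroxyphenyl][(2R,3S)-6-methyl-3,5,7-tris(benzyloxy)-2-[3,4-bis(benzyloxy)phenyl]chroman-8-yl]methanol (both carbinol epimers)
Conditions: Pd(PPh3)4 (5 mol %), morpholine, THF, rt; chromatography on Et3N-deactivated silica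
Reagents that add atoms: none
Why: Tsuji–Trost deallylation; zerovalent palladium ionises the aryl allyl ether and morpholine captures the allyl fragment, under neutral to basic conditions that leave the benzyl ethers and the acid-labile carbinol intact.

Step 9
Reactants: 13 3,4-bis(benzyloxy)benzaldehyde
Product: 14 4-ethynyl-1,2-bis(benzyloxy)benzene (3,4-bis(benzyloxy)phenylacetylene)
Conditions: dimethyl (1-diazo-2-oxopropyl)phosphonate, K2CO3, MeOH/THF, 0 °C to rt
Reagents that add atoms: dimethyl (1-diazo-2-oxopropyl)phosphonate, COP(=O)(OC)C(=[N+]=[N-])C(C)=O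
Why: Ohira–Bestmann modification of the Seyferth–Gilbert homologation; methoxide removes the acetyl group, the diazomethylphosphonate anion olefinates the aldehyde, and loss of N2 with a 1,2-shift gives the terminal alkyne under conditions mild enough for benzyl ethers.

Step 10
Reactants: 12 the free-phenol diaryl carbinol; 14 3,4-bis(benzyloxy)phenylacetylene
Product: 16 (4S)-7-(benzyloxy)-2-[3,4-bis(benzyloxy)phenyl]-4-[(2R,3S)-6-methyl-3,5,7-tris(benzyloxy)-2-[3,4-bis(benzyloxy)phenyl]chroman-8-yl]-4H-chromene, via ortho-quinone methide 15 (not isolated)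
Conditions: (R)-3,3'-bis(2,4,6-triisopropylphenyl)-1,1'-binaphthyl-2,2'-diyl hydrogen phosphate (10 mol %), 14 (3 equiv), 5 Å molecular sieves, toluene, 0 °C to rt; then Et3N
Reagents that add atoms: none
Why: The acid protonates the carbinol hydroxyl of 12 and water leaves, giving quinone methide 15 hydrogen-bonded or ion-paired to the chiral phosphate; ionisation is easy because the cation is flanked by the trioxygenated ring D and the oxygenated ring A. The terminal carbon of 14 adds to the methide carbon (C3–C4 bond), and the vinyl cation at C2, stabilised by the para-benzyloxy group of ring B, is captured by the ring A oxygen (O1–C2 bond). The closest known reaction type is the acid-promoted [4+2] annulation of ortho-hydroxybenzhydrols with arylacetylenes to 2,4-diaryl-4H-chromenes, and chiral phosphoric acids are established catalysts for cycloadditions of ortho-quinone methides. Ring C closes as a six-membered ring in a stepwise formal [4+2] with the quinone methide as the 1-oxadiene, the last event being a 6-endo capture of the linear vinyl cation by oxygen. The only new stereocentre is C4, decided when the alkyne approaches one face of the planar methide carbon; this is meant to be controlled by the 2,4,6-triisopropylphenyl walls of the phosphate bound at the quinone methide oxygen, with the ring F stereocentres as a weak second influence, and incomplete control would leave the (4R) epimer as a diastereomer to be separated. The regiochemistry (aryl on C2, hydrogen on C3) follows from the alkyne polarity, and the chemoselectivity from ring A carrying the only free phenol. Excess alkyne and sieves are used so that capture outruns self-condensation, and the acid is quenched with Et3N because 16 is an acid-labile enol ether.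

Step 11
Reactants: 16 the (4S)-4H-chromene
Product: 18 (2R,3S,4S)-7-(benzyloxy)-2-[3,4-bis(benzyloxy)phenyl]-4-[(2R,3S)-6-methyl-3,5,7-tris(benzyloxy)-2-[3,4-bis(benzyloxy)phenyl]chroman-8-yl]chroman-3-ol, via C3 alkylborane 17 (not isolated)
Conditions: BH3·SMe2, THF, 0 °C to rt; then aq NaOH, H2O2, 0 °C
Reagents that add atoms: hydrogen peroxide, OO
Why: Hydroboration–oxidation of the enol ether; boron goes to C3 (β to oxygen and away from the C2 aryl), the B–H bond adds syn from the face opposite the pseudoaxial ring D at C4, and oxidation proceeds with retention. The C3 hydroxyl thus ends trans to the C4 aryl and cis to the new C2 hydrogen, which is the 2,3-trans-3,4-trans pattern, with C2 and C3 both set by relay from C4.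

Step 12
Reactants: 18 the octa-O-benzyl flavan-3-ol
Product: 19 (2R,3S,4S)-2-(3,4-dihydroxyphenyl)-4-[(2R,3S)-2-(3,4-dihydroxyphenyl)-3,5,7-trihydroxy-6-methylchroman-8-yl]chromane-3,7-diol (the target)
Conditions: H2 (1 atm), Pd(OH)2/C, THF/MeOH, rt; filtration and concentration under Ar
Reagents that add atoms: none
Why: Catalytic hydrogenolysis of the seven aryl benzyl ethers and the one alkyl benzyl ether; the benzylic C–O bonds of rings C and F are cleaved much more slowly under these neutral conditions, and no stereocentre is touched.

## Compound list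

1 | (+)-catechin | O[C@H]1Cc2c(O)cc(O)cc2O[C@@H]1c1ccc(O)c(O)c1 | starting material
2 | 5,7,3',4'-tetra-O-benzyl-(+)-catechin | O[C@H]1Cc2c(OCc9ccccc9)cc(OCc9ccccc9)cc2O[C@@H]1c1ccc(OCc9ccccc9)c(OCc9ccccc9)c1 | intermediate
3 | 3,5,7,3',4'-penta-O-benzyl-(+)-catechin | c1c(OCc9ccccc9)c2c(cc1OCc9ccccc9)O[C@H](c1ccc(OCc9ccccc9)c(OCc9ccccc9)c1)[C@@H](OCc9ccccc9)C2 | intermediate
4 | (2R,3S)-8-bromo-3,5,7-tris(benzyloxy)-2-[3,4-bis(benzyloxy)phenyl]chromane | c1c(OCc9ccccc9)c2c(c(Br)c1OCc9ccccc9)O[C@H](c1ccc(OCc9ccccc9)c(OCc9ccccc9)c1)[C@@H](OCc9ccccc9)C2 | intermediate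
5 | N-{[(2R,3S)-8-bromo-3,5,7-tris(benzyloxy)-2-[3,4-bis(benzyloxy)phenyl]chroman-6-yl]methylidene}-N-methylmethanaminium chloride | C[N+](C)=Cc1c(OCc9ccccc9)c2c(c(Br)c1OCc9ccccc9)O[C@H](c1ccc(OCc9ccccc9)c(OCc9ccccc9)c1)[C@@H](OCc9ccccc9)C2.[Cl-] | intermediate (not isolated)
6 | (2R,3S)-8-bromo-3,5,7-tris(benzyloxy)-2-[3,4-bis(benzyloxy)phenyl]chromane-6-carbaldehyde | O=Cc1c(OCc9ccccc9)c2c(c(Br)c1OCc9ccccc9)O[C@H](c1ccc(OCc9ccccc9)c(OCc9ccccc9)c1)[C@@H](OCc9ccccc9)C2 | intermediate
7 | (2R,3S)-8-bromo-6-methyl-3,5,7-tris(benzyloxy)-2-[3,4-bis(benzyloxy)phenyl]chromane | Cc1c(OCc9ccccc9)c2c(c(Br)c1OCc9ccccc9)O[C@H](c1ccc(OCc9ccccc9)c(OCc9ccccc9)c1)[C@@H](OCc9ccccc9)C2 | intermediate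
8 | 4-(benzyloxy)-2-hydroxybenzaldehyde | O=Cc1ccc(OCc9ccccc9)cc1O | starting material
9 | 2-(allyloxy)-4-(benzyloxy)benzaldehyde | O=Cc1ccc(OCc9ccccc9)cc1OCC=C | intermediate
10 | [(2R,3S)-6-methyl-3,5,7-tris(benzyloxy)-2-[3,4-bis(benzyloxy)phenyl]chroman-8-yl]lithium | Cc1c(OCc9ccccc9)c2c(c([Li])c1OCc9ccccc9)O[C@H](c1ccc(OCc9ccccc9)c(OCc9ccccc9)c1)[C@@H](OCc9ccccc9)C2 | intermediate (not isolated)
11 | [2-(allyloxy)-4-(benzyloxy)phenyl][(2R,3S)-6-methyl-3,5,7-tris(benzyloxy)-2-[3,4-bis(benzyloxy)phenyl]chroman-8-yl]methanol, carbinol epimers | Cc1c(OCc9ccccc9)c2c(c(C(O)c3ccc(OCc9ccccc9)cc3OCC=C)c1OCc9ccccc9)O[C@H](c1ccc(OCc9ccccc9)c(OCc9ccccc9)c1)[C@@H](OCc9ccccc9)C2 | intermediate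
12 | [4-(benzyloxy)-2-hydroxyphenyl][(2R,3S)-6-methyl-3,5,7-tris(benzyloxy)-2-[3,4-bis(benzyloxy)phenyl]chroman-8-yl]methanol, carbinol epimers | Cc1c(OCc9ccccc9)c2c(c(C(O)c3ccc(OCc9ccccc9)cc3O)c1OCc9ccccc9)O[C@H](c1ccc(OCc9ccccc9)c(OCc9ccccc9)c1)[C@@H](OCc9ccccc9)C2 | intermediate
13 | 3,4-bis(benzyloxy)benzaldehyde | O=Cc1ccc(OCc9ccccc9)c(OCc9ccccc9)c1 | starting material
14 | 4-ethynyl-1,2-bis(benzyloxy)benzene | C#Cc1ccc(OCc9ccccc9)c(OCc9ccccc9)c1 | intermediate
15 | 3-(benzyloxy)-6-{[(2R,3S)-6-methyl-3,5,7-tris(benzyloxy)-2-[3,4-bis(benzyloxy)phenyl]chroman-8-yl]methylidene}cyclohexa-2,4-dien-1-one | Cc1c(OCc9ccccc9)c2c(c(C=C3C=CC(OCc9ccccc9)=CC3=O)c1OCc9ccccc9)O[C@H](c1ccc(OCc9ccccc9)c(OCc9ccccc9)c1)[C@@H](OCc9ccccc9)C2 | intermediate (not isolated)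
16 | (4S)-7-(benzyloxy)-2-[3,4-bis(benzyloxy)phenyl]-4-[(2R,3S)-6-methyl-3,5,7-tris(benzyloxy)-2-[3,4-bis(benzyloxy)phenyl]chroman-8-yl]-4H-chromene | Cc1c(OCc9ccccc9)c2c(c([C@@H]3c4ccc(OCc9ccccc9)cc4OC(c4ccc(OCc9ccccc9)c(OCc9ccccc9)c4)=C3)c1OCc9ccccc9)O[C@H](c1ccc(OCc9ccccc9)c(OCc9ccccc9)c1)[C@@H](OCc9ccccc9)C2 | intermediate
17 | C3 alkylborane of 16 (drawn as the monoalkylborane), boron trans to the C4 aryl | Cc1c(OCc9ccccc9)c2c(c([C@@H]3c4ccc(OCc9ccccc9)cc4O[C@H](c4ccc(OCc9ccccc9)c(OCc9ccccc9)c4)[C@H]3B)c1OCc9ccccc9)O[C@H](c1ccc(OCc9ccccc9)c(OCc9ccccc9)c1)[C@@H](OCc9ccccc9)C2 | intermediate (not isolated)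
18 | (2R,3S,4S)-7-(benzyloxy)-2-[3,4-bis(benzyloxy)phenyl]-4-[(2R,3S)-6-methyl-3,5,7-tris(benzyloxy)-2-[3,4-bis(benzyloxy)phenyl]chroman-8-yl]chroman-3-ol | Cc1c(OCc9ccccc9)c2c(c([C@@H]3c4ccc(OCc9ccccc9)cc4O[C@H](c4ccc(OCc9ccccc9)c(OCc9ccccc9)c4)[C@H]3O)c1OCc9ccccc9)O[C@H](c1ccc(OCc9ccccc9)c(OCc9ccccc9)c1)[C@@H](OCc9ccccc9)C2 | intermediate
19 | (2R,3S,4S)-2-(3,4-dihydroxyphenyl)-4-[(2R,3S)-2-(3,4-dihydroxyphenyl)-3,5,7-trihydroxy-6-methylchroman-8-yl]chromane-3,7-diol | Cc1c(O)c2c(c([C@@H]3c4ccc(O)cc4O[C@H](c4ccc(O)c(O)c4)[C@H]3O)c1O)O[C@H](c1ccc(O)c(O)c1)[C@@H](O)C2 | target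

## Step count and least certain steps

Total: 12 steps. Longest linear sequence: 10 steps (steps 1, 2, 3, 4, 5, 7, 8, 10, 11, 12). Steps 6 and 9 are one-step side branches.

**Step 10 (key step).**
- What may go wrong: poor facial selectivity at C4, because the alkyne has no hydrogen-bond donor to hold it against the phosphate. Capture by the weakly nucleophilic alkyne may be slow, so the quinone methide condenses with the electron-rich rings of a second molecule. Acid-promoted reversal, with loss of ring D from C4 of the product to give a flavylium ion, would scramble C4.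
- Remedy inside the strategy: the more acidic N-triflyl phosphoramide of the same binaphthyl scaffold.
- Fallback with known chemistry, from 12 back to 16: commercial 1-[3,4-bis(benzyloxy)phenyl]ethanone F1 is converted with NH2OH·HCl and pyridine into its oxime F2, and Fe powder with Ac2O and AcOH gives N-{1-[3,4-bis(benzyloxy)phenyl]ethenyl}acetamide F3. Under the same chiral phosphoric acid this enamide, whose N–H binds the phosphoryl oxygen, undergoes the well-precedented [4+2] cycloaddition with the quinone methide from 12 to give the 2-acetamidochroman F4. Brief warming with a catalytic sulfonic acid eliminates acetamide and returns to 16.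

**Step 11.**
- What may go wrong: incomplete hydroboration of the trisubstituted enol ether next to the bulky ring D, hydrolysis of the enol ether before it reacts, or β-elimination of the β-aryloxy borane, which would open ring C.
- Fallback, from 16 back to 18: dihydroxylation with catalytic OsO4 and N-methylmorpholine N-oxide, again from the face opposite ring D, should give the 2-hydroxy-flavan-3-ol (cyclic hemiketal) F5. Ionic reduction of the hemiketal with Et3SiH and BF3·OEt2 at low temperature, the reaction type used for aryl C-glycosides, delivers hydride to the C2 oxocarbenium ion anti to the C4 aryl and gives 18.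

**Step 4 (with step 5).**
- What may go wrong: sluggish attack at a position flanked by two benzyloxy groups on a ring already deactivated by bromine, loss of bromine by ipso attack, or cleavage of a benzyl ether by the acidic medium. In step 5 acid-induced debenzylation or protodebromination is possible.
- Fallback, from 4 back to 7, bypassing 5 and 6: iodination of 4 with N-iodosuccinimide and catalytic CF3CO2H gives (2R,3S)-8-bromo-6-iodo-3,5,7-tris(benzyloxy)-2-[3,4-bis(benzyloxy)phenyl]chromane F6. Selective iodine–lithium exchange with n-BuLi (1.0 equiv) at −95 °C gives the 6-lithio-8-bromo species F7, and MeI then gives 7.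

**Step 8.**
- What may go wrong: C-allylation of the electron-rich phenolate by the allyl–palladium intermediate, or premature ionisation of the product carbinol during work-up or chromatography, followed by self-condensation.
- Fallback, from 7 and 8 to 12, omitting steps 6 and 8: aldehyde 8 is deprotonated with NaH in THF to sodium 5-(benzyloxy)-2-formylphenolate F8, which is added to aryllithium 10 at −78 °C. A neutral quench gives 12 directly, to be used crude in step 10.

**Step 12.**
- What may go wrong: over-reduction with cleavage of the benzylic C–O bonds of rings C and F, stalling because partially debenzylated intermediates are poorly soluble, and air oxidation of the catechols during isolation.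
- Fallback, from 18 to 19: non-reductive debenzylation with BCl3 and pentamethylbenzene as cation scavenger in CH2Cl2 at −78 °C. No new compound is made.

## Further compounds

F1 | step 10 | 1-[3,4-bis(benzyloxy)phenyl]ethanone | CC(=O)c1ccc(OCc9ccccc9)c(OCc9ccccc9)c1
F2 | step 10 | 1-[3,4-bis(benzyloxy)phenyl]ethanone oxime | CC(=NO)c1ccc(OCc9ccccc9)c(OCc9ccccc9)c1
F3 | step 10 | N-{1-[3,4-bis(benzyloxy)phenyl]ethenyl}acetamide | C=C(NC(C)=O)c1ccc(OCc9ccccc9)c(OCc9ccccc9)c1
F4 | step 10 | N-{(4S)-7-(benzyloxy)-2-[3,4-bis(benzyloxy)phenyl]-4-[(2R,3S)-6-methyl-3,5,7-tris(benzyloxy)-2-[3,4-bis(benzyloxy)phenyl]chroman-8-yl]chroman-2-yl}acetamide, C2 epimers | Cc1c(OCc9ccccc9)c2c(c([C@@H]3c4ccc(OCc9ccccc9)cc4OC(NC(C)=O)(c4ccc(OCc9ccccc9)c(OCc9ccccc9)c4)C3)c1OCc9ccccc9)O[C@H](c1ccc(OCc9ccccc9)c(OCc9ccccc9)c1)[C@@H](OCc9ccccc9)C2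
F5 | step 11 | (3S,4S)-7-(benzyloxy)-2-[3,4-bis(benzyloxy)phenyl]-4-[(2R,3S)-6-methyl-3,5,7-tris(benzyloxy)-2-[3,4-bis(benzyloxy)phenyl]chroman-8-yl]chromane-2,3-diol, C2 hemiketal epimers | Cc1c(OCc9ccccc9)c2c(c([C@@H]3c4ccc(OCc9ccccc9)cc4OC(O)(c4ccc(OCc9ccccc9)c(OCc9ccccc9)c4)[C@H]3O)c1OCc9ccccc9)O[C@H](c1ccc(OCc9ccccc9)c(OCc9ccccc9)c1)[C@@H](OCc9ccccc9)C2
F6 | step 4 | (2R,3S)-8-bromo-6-iodo-3,5,7-tris(benzyloxy)-2-[3,4-bis(benzyloxy)phenyl]chromane | Ic1c(OCc9ccccc9)c2c(c(Br)c1OCc9ccccc9)O[C@H](c1ccc(OCc9ccccc9)c(OCc9ccccc9)c1)[C@@H](OCc9ccccc9)C2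
F7 | step 4 | [(2R,3S)-8-bromo-3,5,7-tris(benzyloxy)-2-[3,4-bis(benzyloxy)phenyl]chroman-6-yl]lithium | [Li]c1c(OCc9ccccc9)c2c(c(Br)c1OCc9ccccc9)O[C@H](c1ccc(OCc9ccccc9)c(OCc9ccccc9)c1)[C@@H](OCc9ccccc9)C2
F8 | step 8 | sodium 5-(benzyloxy)-2-formylphenolate | [Na+].[O-]c1cc(OCc9ccccc9)ccc1C=O
F0 | step 12 | none | none
A1 | alternative 1 | ring D phenol from the benzannulation, with the upper flavan at C8', the cinnamyl chain at C4a', benzyloxy at C5', triisopropylsiloxy at C7' and free hydroxyl at C8a' | Cc1c(OCc9ccccc9)c(C/C=C/c2ccc(OCc9ccccc9)c(OCc9ccccc9)c2)c(O)c([C@@H]2c3ccc(OCc9ccccc9)cc3O[C@H](c3ccc(OCc9ccccc9)c(OCc9ccccc9)c3)[C@H]2OCc9ccccc9)c1O[Si](C(C)C)(C(C)C)C(C)C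
A2 | alternative 1 | (2R,3S,4R)-3,7-bis(benzyloxy)-2-[3,4-bis(benzyloxy)phenyl]-4-[(triisopropylsiloxy)ethynyl]chromane (geometry as in 18) | CC(C)[Si](OC#C[C@@H]1c2ccc(OCc9ccccc9)cc2O[C@H](c2ccc(OCc9ccccc9)c(OCc9ccccc9)c2)[C@H]1OCc9ccccc9)(C(C)C)C(C)C
A3 | alternative 1 | 3-(benzyloxy)-4-{(E)-3-[3,4-bis(benzyloxy)phenyl]prop-2-enyl}-2-methylcyclobut-2-en-1-one | CC1=C(OCc9ccccc9)C(C/C=C/c2ccc(OCc9ccccc9)c(OCc9ccccc9)c2)C1=O
A4 | alternative 2 | octa-O-benzyl ether of the target with free C3' hydroxyl | Cc1c(OCc9ccccc9)c2c(c([C@@H]3c4ccc(OCc9ccccc9)cc4O[C@H](c4ccc(OCc9ccccc9)c(OCc9ccccc9)c4)[C@H]3OCc9ccccc9)c1OCc9ccccc9)O[C@H](c1ccc(OCc9ccccc9)c(OCc9ccccc9)c1)[C@@H](O)C2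
A5 | alternative 2 | ring D aryl ether of the epoxy alcohol: the O1'–C2' ether carrying the C3'–C4' terminal epoxide, with C4a' unsubstituted | Cc1c(OCc9ccccc9)cc(O[C@H](c2ccc(OCc9ccccc9)c(OCc9ccccc9)c2)[C@@H]2CO2)c([C@@H]2c3ccc(OCc9ccccc9)cc3O[C@H](c3ccc(OCc9ccccc9)c(OCc9ccccc9)c3)[C@H]2OCc9ccccc9)c1OCc9ccccc9
A6 | alternative 3 | nona-O-benzyl ether of the target | Cc1c(OCc9ccccc9)c2c(c([C@@H]3c4ccc(OCc9ccccc9)cc4O[C@H](c4ccc(OCc9ccccc9)c(OCc9ccccc9)c4)[C@H]3OCc9ccccc9)c1OCc9ccccc9)O[C@H](c1ccc(OCc9ccccc9)c(OCc9ccccc9)c1)[C@@H](OCc9ccccc9)C2
A7 | alternative 3 | 2-(benzyloxy)-3-[3-(benzyloxy)phenoxy]-3-[3,4-bis(benzyloxy)phenyl]propanal, configured as C3 and C2 of the upper unit | O(Cc9ccccc9)c1cccc(O[C@H](c2ccc(OCc9ccccc9)c(OCc9ccccc9)c2)[C@H](C=O)OCc9ccccc9)c1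
A8 | alternative 3 | (2R,3S)-6-methyl-3,5,7-tris(benzyloxy)-2-[3,4-bis(benzyloxy)phenyl]chromane | Cc1c(OCc9ccccc9)c2c(cc1OCc9ccccc9)O[C@H](c1ccc(OCc9ccccc9)c(OCc9ccccc9)c1)[C@@H](OCc9ccccc9)C2
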